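**Assumption:** both phenols are carried as TBS ethers. The (S)-benzyloxazolidinone Evans syn-aldol sets the (7S,8R) sense, by analogy with the classical (2S,3S) benzaldehyde adduct. The (S,S)-Ru-TsDPEN catalyst delivers the (S)-carbinol.

## Retrosynthetic overview
- The target comes from a last-stage Mitsunobu cyclodehydration of a C9-silylated tetraol; the C7–O bond is retained, which makes the tetrahydrofuran ring.
- That tetraol comes from borohydride opening of a trans,trans-γ-lactone carrying the C7′ carbinol, set by catalyst-controlled transfer hydrogenation with dynamic kinetic resolution.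
- The lactone comes from a desymmetrizing Evans syn-aldol of succinyl bis(oxazolidinone) with silyl-vanillin, followed by lactonization onto the second imide.
- The lactone ring is formed first (step 4) and the tetrahydrofuran last (step 11).

## Route

**Step 1**
Reactants: 1 vanillin
Product: 2 4-(tert-butyldimethylsilyloxy)-3-methoxybenzaldehyde
Conditions: TBSCl, imidazole, DMF, 0 °C → rt
Reagents that add atoms: TBSCl, CC(C)(C)[Si](C)(C)Cl
Why: Silylation of the phenol gives a protecting group that survives enolate, hydride and transfer-hydrogenation chemistry and is removed at the end with fluoride.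

**Step 2**
Reactants: 3 succinyl chloride; 4 (S)-4-benzyloxazolidin-2-one (2.1 equiv)
Product: 5 (S,S)-1,1′-succinylbis(4-benzyloxazolidin-2-one)
Conditions: n-BuLi (2.1 equiv), THF, −78 °C; then 3, −78 °C → 0 °C
Reagents that add atoms: none
Why: Bis-N-acylation of the lithiated oxazolidinone gives a symmetric, C2-related diimide, which is the simple precursor for desymmetrization.

**Step 3**
Reactants: 5 bis-imide; 2 silyl-vanillin
Product: 6 (2S,3S)-3-hydroxy-3-aryl-2-[2-oxo-2-((S)-4-benzyl-oxazolidin-3-yl)ethyl]propanoyl-(S)-oxazolidinone, the syn aldol adduct (C7 S, C8 R in lignan sense)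
Conditions: Bu2BOTf (1.05 equiv), iPr2NEt (1.2 equiv), CH2Cl2, −78 → 0 °C; then 2 (0.9 equiv), −78 → 0 °C; pH 7 buffer, MeOH, H2O2
Reagents that add atoms: none
Why: Evans Z(O)-boron enolate syn-aldol via a Zimmerman–Traxler chair, with the aldehyde attacking the face opposite the benzyl group, sets C7 and C8 together.
Proposed new method: Mono-enolization of a symmetric succinyl diimide with about one equivalent of boron triflate and amine, then a single Evans syn-aldol, breaks the symmetry. The second imide lies too far away to be enolized once the first aldolate forms. The closest known reaction is the Evans syn-aldol of N-acyl oxazolidinones.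

**Step 4**
Reactants: 6 hydroxy bis-imide
Product: 7 (4S,5S)-5-aryl-4-[(S)-4-benzyl-2-oxooxazolidine-3-carbonyl]oxolan-2-one (trans lactone), with recovered 4
Conditions: DMAP (10 mol %), toluene, 50 °C
Reagents that add atoms: none
Why: The C7 hydroxyl attacks the distal imide in a 5-exo acyl transfer (lactonization), expelling the auxiliary; the syn aldol stereochemistry makes the 4,5-disubstituted lactone trans.

**Step 5**
Reactants: 7 lactone-imide
Product: 8 (4R,5S)-4-(hydroxymethyl)-5-aryl-oxolan-2-one, with recovered 4
Conditions: LiBH4 (1.1 equiv), H2O (1.1 equiv), Et2O, 0 °C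
Reagents that add atoms: none
Why: LiBH4/H2O cleaves Evans imides chemoselectively to the primary alcohol (Penning-type conditions) and leaves the lactone. No stereocenter is touched.

**Step 6**
Reactants: 8 hydroxymethyl lactone
Product: 9 (4R,5S)-4-(TBSO-methyl)-5-aryl-oxolan-2-one
Conditions: TBSCl, imidazole, DMF, 0 °C
Reagents that add atoms: TBSCl, CC(C)(C)[Si](C)(C)Cl
Why: Protecting C9 lets the later cyclization involve only C9′ and C7, and removes the acidic imide α-H that would otherwise cause E1cB ring opening.

**Step 7**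
Reactants: 9 lactone; 2 silyl-vanillin
Product: 10 (3R,4R,5S)-3-[hydroxy(aryl)methyl]-4-(TBSO-methyl)-5-aryl-oxolan-2-one (C7′ epimeric mixture)
Conditions: LiHMDS (1.1 equiv), THF, −78 °C; then 2 (1.2 equiv), −78 °C
Reagents that add atoms: none
Why: Lactone-enolate aldol, with the aldehyde approaching trans to the C4 substituent, sets C8′ trans to C8; the carbinol C7′ is left unresolved because it is fixed in step 9.

**Step 8**
Reactants: 10 aldol adduct
Product: 11 3-aroyl lactone (β-keto lactone; C8′ epimerizable)
Conditions: Dess–Martin periodinane, NaHCO3, CH2Cl2, rt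
Reagents that add atoms: none
Why: Oxidation of the secondary benzylic alcohol erases the C7′ mixture and makes C8′ a dynamic, very acidic stereocenter.

**Step 9**
Reactants: 11 3-aroyl lactone
Product: 12 (3R,4R,5S)-3-[(S)-hydroxy(aryl)methyl]-4-(TBSO-methyl)-5-aryl-oxolan-2-one
Conditions: RuCl[(S,S)-TsDPEN](p-cymene) (2 mol %), HCO2H/Et3N (5:2), CH2Cl2, 35 °C
Reagents that add atoms: none (hydrogen only)
Why: Noyori–Ikariya asymmetric transfer hydrogenation with dynamic kinetic resolution; the catalyst chooses the aryl-ketone face (C7′ S), and the rapidly epimerizing C8′ resolves to the trans (thermodynamic) epimer.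
Proposed new method: The closest known reaction is DKR transfer hydrogenation of α-substituted β-keto esters. Here the substrate is a 3-aroyl-4,5-trans lactone whose enolizable C8′–H lets the ketone isomers interconvert faster than they are reduced.

**Step 10**
Reactants: 12 hydroxy lactone
Product: 13 (7S,8R,8′S,7′S)-2,3-bis(hydroxymethyl)-1,4-diarylbutane-1,4-diol, 9-O-TBS (aryl = 4-TBSO-3-MeO-phenyl)
Conditions: LiBH4 (4 equiv), THF, 0 → 40 °C
Reagents that add atoms: none
Why: Borohydride reduces the γ-lactone to the diol, freeing C7–OH and C9′–OH while leaving the TBS ethers and all four stereocenters untouched.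

**Step 11**
Reactants: 13 tetraol
Product: 14 tris-TBS-protected target
Conditions: PPh3 (1.5 equiv), DIAD (1.5 equiv), THF, 0 → 25 °C
Reagents that add atoms: none
Why: Mitsunobu cyclodehydration activates the primary C9′–OH, and the C7 hydroxyl closes the ring by 5-exo-tet displacement, so C7 keeps its configuration; C9–OTBS cannot compete and C7′–OH cannot form a five-membered ring.

**Step 12**
Reactants: 14 protected THF
Product: 15 target, (2S,3R,4S)-2-(4-hydroxy-3-methoxyphenyl)-4-[(S)-hydroxy(4-hydroxy-3-methoxyphenyl)methyl]oxolane-3-methanol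
Conditions: TBAF (3.6 equiv), AcOH (1 equiv), THF, 0 °C → rt
Reagents that add atoms: none
Why: Fluoride removes the aliphatic and both aryl TBS ethers; no carbonyl is present, so nothing can epimerize.

## Compound list
1 | vanillin | COc1cc(C=O)ccc1O | starting material
2 | 4-(TBSO)-3-methoxybenzaldehyde | COc1cc(C=O)ccc1O[Si](C)(C)C(C)(C)C | intermediate
3 | succinyl chloride | ClC(=O)CCC(=O)Cl | starting material
4 | (S)-4-benzyloxazolidin-2-one | O=C1N[C@@H](Cc2ccccc2)CO1 | starting material
5 | (S,S)-succinyl bis-imide | O=C(CCC(=O)N1[C@@H](Cc2ccccc2)COC1=O)N1[C@@H](Cc2ccccc2)COC1=O | intermediate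
6 | syn aldol adduct | O=C(N1[C@@H](Cc2ccccc2)COC1=O)C[C@@H]([C@H](O)c1ccc(O[Si](C)(C)C(C)(C)C)c(OC)c1)C(=O)N1[C@@H](Cc2ccccc2)COC1=O | intermediate
7 | trans lactone-imide | O=C1O[C@H](c2ccc(O[Si](C)(C)C(C)(C)C)c(OC)c2)[C@@H](C(=O)N3[C@@H](Cc4ccccc4)COC3=O)C1 | intermediate
8 | hydroxymethyl lactone | O=C1O[C@H](c2ccc(O[Si](C)(C)C(C)(C)C)c(OC)c2)[C@@H](CO)C1 | intermediate
9 | TBS-protected lactone | O=C1O[C@H](c2ccc(O[Si](C)(C)C(C)(C)C)c(OC)c2)[C@@H](CO[Si](C)(C)C(C)(C)C)C1 | intermediate
10 | lactone aldol adduct (C7′ mixture) | O=C1O[C@H](c2ccc(O[Si](C)(C)C(C)(C)C)c(OC)c2)[C@@H](CO[Si](C)(C)C(C)(C)C)[C@@H]1C(O)c1ccc(O[Si](C)(C)C(C)(C)C)c(OC)c1 | intermediate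
11 | 3-aroyl lactone | O=C1O[C@H](c2ccc(O[Si](C)(C)C(C)(C)C)c(OC)c2)[C@@H](CO[Si](C)(C)C(C)(C)C)[C@@H]1C(=O)c1ccc(O[Si](C)(C)C(C)(C)C)c(OC)c1 | intermediate
12 | hydroxy lactone | O=C1O[C@H](c2ccc(O[Si](C)(C)C(C)(C)C)c(OC)c2)[C@@H](CO[Si](C)(C)C(C)(C)C)[C@@H]1[C@H](O)c1ccc(O[Si](C)(C)C(C)(C)C)c(OC)c1 | intermediate
13 | 9-O-TBS tetraol | OC[C@@H]([C@H](O)c1ccc(O[Si](C)(C)C(C)(C)C)c(OC)c1)[C@H](CO[Si](C)(C)C(C)(C)C)[C@H](O)c1ccc(O[Si](C)(C)C(C)(C)C)c(OC)c1 | intermediate
14 | tris-TBS tetrahydrofuran | COc1cc([C@@H](O)[C@@H]2CO[C@H](c3ccc(O[Si](C)(C)C(C)(C)C)c(OC)c3)[C@H]2CO[Si](C)(C)C(C)(C)C)ccc1O[Si](C)(C)C(C)(C)C | intermediate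
15 | target | COc1cc([C@@H](O)[C@@H]2CO[C@H](c3ccc(O)c(OC)c3)[C@H]2CO)ccc1O | target

**Total steps:** 12. **Longest linear sequence:** 11.

## Three steps most likely to fail
1. **Step 3 (desymmetrizing mono-aldol).** Bis-aldol formation or competing enolization of the second imide could cut the yield.
   Fallback: build lactone 8/9 by a different route. Noyori hydrogenation of the TBS-aryl β-keto tert-butyl ester gives the (S)-β-hydroxy ester. Its Fráter–Seebach dianion is alkylated with methyl bromoacetate, then lactonized and epimerized to the trans lactone. Finally the tert-butyl ester is cleaved and reduced with BH3 to the hydroxymethyl lactone 8.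
2. **Step 9 (transfer hydrogenation with dynamic kinetic resolution).** A β-keto lactone that exists largely as its enol may react slowly or give the wrong C7′/C8′ relationship.
   Fallback: skip the oxidation and transfer hydrogenation. Carry the C7′ epimeric aldol mixture 10 through the lactone reduction (step 10) and Mitsunobu ring closure (step 11), separate the THF epimers, oxidize C7′ with MnO2, and reduce the stable trans-THF ketone with Me-CBS/BH3, using whichever catalyst enantiomer delivers the (7′S)-carbinol.
3. **Step 5 (LiBH4 imide-over-lactone chemoselectivity).** Over-reduction of the lactone to the diol is the concern.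
   Fallback: remove the auxiliary with LiOOH (LiOH, H2O2, THF/H2O, 0 °C) to the lactone-acid, then reduce the acid selectively with BH3·SMe2 to give 8.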